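All runs are simulated for substances that don't exist; noise was put on by code.

Time is held fixed in this row: flasks of Q, dosed with the same charge of Z, are all read after 5.0 h.

| setting | theta | alpha | gamma | Friday's | Monday's | Thursday's |
|---|---|---|---|---|---|---|
| Q | 0.015 M | 0.017 M | 0.029 M | 0.012 M | 0.020 M | 0.030 M |
| Z | 0.040 M (fed, over 15 min) | 0.040 M (fed, over 15 min) | 0.040 M (fed, over 15 min) | 0.0400 M (fed, over 15 min) | 0.0400 M (fed, over 15 min) | 0.0400 M (fed, over 15 min) |
| remark | run made earlier; the fed solution adds 0.20 times the starting volume | run made earlier; the fed solution adds 0.20 times the starting volume | run made earlier; the fed solution adds 0.20 times the starting volume | the fed solution adds 0.20 times the starting volume | the fed solution adds 0.20 times the starting volume | the fed solution adds 0.20 times the starting volume |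
| time |  |  |  | 5.0 h | 5.0 h | 5.0 h |

| run | time / h | G / % | Q / % |
|---|---|---|---|
| theta | 0.200 | 0 | 63.9 |
| theta | 0.667 | 2.5 | 9.4 |
| theta | 1.33 | 7.4 | 1.6 |
| theta | 2.00 | 12.3 | 2.6 |
| theta | 2.50 | 14.3 | 0.5 |
| alpha | 0.500 | 2.4 | 16.5 |
| alpha | 1.00 | 4.3 | 4.3 |
| alpha | 1.50 | 6.9 | 2.4 |
| alpha | 2.00 | 12.2 | 2.5 |
| alpha | 2.50 | 14.2 | 1.3 |
| gamma | 0.500 | 0.1 | 25.1 |
| gamma | 1.00 | 4.6 | 10.0 |
| gamma | 1.50 | 4.0 | 7.2 |
| gamma | 2.00 | 6.5 | 3.5 |
| gamma | 2.50 | 6.4 | 2.8 |

(readings scatter by 1 percentage point)

- charges are per starting volume, the dose included; the dosed solution carries all of it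
- "hardly changes" means that all values lie within two and a half points (for a concentration: within two and a half percent of the largest)
- a reading of Q is of its free form alone

- [G] at the end for Friday's, Monday's, Thursday's, in this order
- how the row runs (falls all the way / rises, then falls / rises all the way / falls, then rises / hardly changes)

In the theta run Q is down to 1.6% at 1.33 h, yet G stands at 7.4%. So Q passes quickly into an intermediate, and G grows from it slowly. Two chemists dispute what the slow step needs.

The first holds that it is first order in the intermediate, so that G is a fixed percentage of the Q charged. She points to theta's 14.3% and alpha's 14.2% at 2.50 h, and her row rises all the way.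

The second points to gamma's 6.4%, about half of theta's at that time. He holds that each Q takes one Z first and that the slow step then consumes the Z beyond that equivalent. On his view its rate follows the surplus product S, the Q charged times the excess of the Z charge over the Q charge 4.00 × 10⁻⁴ M^2, given here for Monday's.

The percentage yield then follows the surplus, on his view. That surplus is 25.0 mM in theta and 11.0 mM in gamma, a ratio of 0.440, against 0.448 read from the yields, each reading carrying a scatter of 1 percentage point.

He solves both ends. With little Q the surplus barely moves, the step is pseudo-first-order and S goes as Q, which is her case. With Q near the Z charge, S goes as the surplus. Joined, S peaks at 20.0 mM, half the Z charge. Friday's has 3.36 × 10⁻⁴ M^2 and Thursday's 3.00 × 10⁻⁴ M^2, so Monday's stands highest.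

The forecast is his side's number: 0.0038 M, 0.0045 M and 0.0034 M, reckoned “on a per-starting-volume basis”, so that the row rises, then falls.

The flask gives 0.00316 M, 0.00384 M and 0.00320 M: the row rises, then falls, and he wins the shape. Her rise holds below the turn at 0.021 M.

    Q + Z ⇌ J (K = 90.0 M⁻¹, k = 0.0120 M⁻¹ s⁻¹)
    Z + X → G (k = 0.00120 M⁻¹ s⁻¹)
    Q + Z → X (k = 0.0390 M⁻¹ s⁻¹)

The length of the run is the largest single effect proved on Thursday's: ten times the time lifts [G] from 0.00320 M to 0.00819 M. In that longer Thursday's run the surplus factor of S shows: Thursday's S over the square of its Q charge is 33.3%, and G at 50.0 h stands at 32.8% of the Q charged, with Z at 0.438% of its charge.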